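I began from a leftover. Each electrophile that reacts takes one nucleophile, so in this flask, charged with 0.900 equiv of nucleophile, nucleophile is the limiting reagent and part of the electrophile has no partner. That part, one minus the ratio of nucleophile to electrophile, I call the leftover, 10.0 % of the charge.

| flask | electrophile | nucleophile | remark | time |
|---|---|---|---|---|
| teal | 2 M | 0.90 equiv | the very flask that is asked about, followed so far |  |
| flask | 2.0 M | 0.900 equiv |  | 3.0 d |

- teal (time / h: electrophile / %, product / %): 1.33: 37.1, 61.9; 4.00: 27.2, 73.4; 8.00: 20.2, 79.2; 12.0: 20.5, 81.8; 15.0: 18.5, 80.3; 20.0: 16.5, 82.8

(readings scatter by 1 percentage point)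

- part of the electrophile that has reacted at 3.0 d
- share of the unused nucleophile that is free and not bound as protonated nucleophile, at 3.0 d

- what is said of product includes crystals
- crystals is a solid; its amount is given per volume of the solution
- what was read earlier has a scatter of 1 percentage point, one standard deviation
- on the list of suspects stand: electrophile + nucleophile -> acid set free + product; nucleophile + acid set free <-> protonated nucleophile; crystals <-> product
- the earlier runs do not show how much of nucleophile is bound; that part of a forecast is a guess

Was one number enough? It gives the floor for the electrophile, but not when the flask arrives there. At 20.0 h the teal reading stood 6.5 percentage points above that floor, with a scatter of 1 point. The readings had fallen 3.7 points since 8.00 h. That pace, kept up to 3.0 d, would cover 16 points, more than the gap. But the pace had been slowing, so I expected c just under 90.0 %.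

The forecast gave c as 88.5 % (86.5 % to 89.8 %), holding that the electrophile “caps at 90% conversion”. It gave fr as 11 % (4 % to 28 %), largely a guess, since the readings do not show bound nucleophile.

The flask gave c as 89.1 % and fr as 2.51 %, the second below the forecast's range. At 3.00 d free nucleophile in this flask stood at 0.0263 % of its charge, beside 0.0184 M of protonated nucleophile. The electrophile of this flask stood at 11 %, 0.94 points above the leftover, and at 30.0 d it stood at 10.0 %, the leftover itself.

    electrophile + nucleophile → acid set free + product (k = 0.00150 L mol⁻¹ s⁻¹)
    nucleophile + acid set free ⇌ protonated nucleophile, settled at all times (K = 22.0 L mol⁻¹)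
    crystals ⇌ product, rate k3*(cs3 - [product]) while solid is left; crystals form when [product] > cs3 (solubility = 0.120 M, k = 0.00410 s⁻¹)

In a second flask, charged with 0.230 equiv of nucleophile and otherwise the same, the leftover comes to 77.0 %. The computed flask held 77.0 % of its electrophile at 3.00 d.

The runs were generated by integration from invented constants; noise was put on by code.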